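**Strategy.** Everything rests on the C7–C8 bond, the fusion bond that the nine-membered carbocycle (C1, C3–C10) shares with the γ-lactone and whose two carbons both carry oxygen. A SmI2 ketyl coupling of a C7 aldehyde with the C8 ketone of a β-keto ester closes the nine-membered ring as a samarium-bridged cis-diol, and the C7 alkoxide lactonizes onto C19 in the same flask. The precursor is a cis-diquinane with two arms on C3 and C10; the diquinane comes from an intramolecular Diels–Alder adduct of a 5,5-disubstituted cyclopentadiene, whose extra C4–C12 bond is cut by periodate to unveil the C4 aldehyde and C12 ketone.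

Key step: step 19

Remark (numbering, briarane-type): C1 quaternary carbon with methyl C15; C2=C14 ring alkene; C3; C4 (OAc); C5 (=C16H2); C6 (Cl); C7 (lactone O–CH); C8 (tertiary OH); C9 (OAc); C10; C11 (OH, methyl C20); C12 (ketone); C13; C17 (methyl C18); C19 (lactone C=O). "α" is the diquinane face that carries the C1 methyl and H13.

**Fragment C5–C7 (C16)**

Step 1
Reactants: 1 (S)-2,2-dimethyl-1,3-dioxolane-4-carbaldehyde
Product: 2 (R)-4-ethynyl-2,2-dimethyl-1,3-dioxolane
Conditions: dimethyl (1-diazo-2-oxopropyl)phosphonate, K2CO3, MeOH, 0 °C to rt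
Reagents that add atoms: dimethyl (1-diazo-2-oxopropyl)phosphonate, COP(=O)(OC)C(=[N+]=[N-])C(C)=O
Why: Ohira–Bestmann (Seyferth–Gilbert) homologation should turn the aldehyde into the terminal alkyne without touching the chiral-pool stereocenter that becomes C6.

Step 2
Reactants: 2 (R)-4-ethynyl-2,2-dimethyl-1,3-dioxolane
Product: 4 (S)-3-iodobut-3-ene-1,2-diol, via iodoalkene acetonide 3 (not isolated)
Conditions: NaI, Me3SiCl, H2O, MeCN, 0 °C to rt; then MeOH, rt
Reagents that add atoms: sodium iodide, [Na+].[I-]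
Why: HI made in the flask should add in the Markovnikov sense (alkyne hydroiodination) to give the 2-iodoalkene and then cleave the acetonide by acid-catalysed transacetalization.

Step 3
Reactants: 4 (S)-3-iodobut-3-ene-1,2-diol
Product: 5 (S)-3-iodo-1,2-bis(triethylsilyloxy)but-3-ene
Conditions: Et3SiCl, imidazole, DMF, 0 °C
Reagents that add atoms: chlorotriethylsilane, CC[Si](CC)(CC)Cl
Why: Standard silylation of both hydroxyls gives a primary ether that can later be oxidized selectively and a secondary ether that survives to the key step.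

**Core**

Step 4
Reactants: 6 2-methylcyclopentane-1,3-dione; 7 2-bromo-N-methoxy-N-methylacetamide
Product: 8 N-methoxy-N-methyl-2-(1-methyl-2,5-dioxocyclopentyl)acetamide
Conditions: K2CO3, Bu4NI (cat.), MeCN, 60 °C
Reagents that add atoms: none
Why: C-alkylation (SN2) of the dione enolate creates the future quaternary C1 together with C10 and C11.

Step 5
Reactants: 8 N-methoxy-N-methyl-2-(1-methyl-2,5-dioxocyclopentyl)acetamide
Product: 9 5-[2-(methoxy(methyl)amino)-2-oxoethyl]-5-methylcyclopenta-1,3-diene-1,4-diyl bis(trifluoromethanesulfonate)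
Conditions: KN(SiMe3)2 (2.2 equiv), PhNTf2 (2.2 equiv), THF, −78 to 0 °C
Reagents that add atoms: N-phenylbis(trifluoromethanesulfonimide), O=S(=O)(N(c1ccccc1)S(=O)(=O)C(F)(F)F)C(F)(F)F
Why: Double enol triflation can only enolize away from the quaternary carbon, so both ketones should end as vinyl triflates of a cyclopentadiene.

Step 6
Reactants: 9 bis(enol triflate)
Product: 10 N-methoxy-N-methyl-2-(1-methylcyclopenta-2,4-dien-1-yl)acetamide
Conditions: Pd(OAc)2 (5 mol %), PPh3, HCO2H, Bu3N, DMF, 60 °C
Reagents that add atoms: none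
Why: Palladium-catalysed formate reduction of vinyl triflates should give the 5,5-disubstituted cyclopentadiene, which has no hydrogen at C1 and so cannot isomerize by 1,5-hydrogen shift.

Step 7
Reactants: 10 N-methoxy-N-methyl-2-(1-methylcyclopenta-2,4-dien-1-yl)acetamide
Product: 11 1-(methoxymethoxy)-3-(1-methylcyclopenta-2,4-dien-1-yl)propan-2-one
Conditions: Bu3SnCH2OCH2OMe, n-BuLi, THF, −78 °C; then 10, −78 °C; aq. NH4Cl
Reagents that add atoms: tributyl[(methoxymethoxy)methyl]stannane, CCCC[Sn](CCCC)(CCCC)COCOC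
Why: Weinreb ketone synthesis with the α-alkoxymethyllithium from tin–lithium exchange should stop at the ketone and bring in C12 with its oxygen.

Step 8
Reactants: 11 1-(methoxymethoxy)-3-(1-methylcyclopenta-2,4-dien-1-yl)propan-2-one
Product: 13 (Z)-3,4-bis(methoxymethoxy)-1-(1-methylcyclopenta-2,4-dien-1-yl)but-3-en-2-one, via sodium hydroxymethylene enolate 12 (not isolated)
Conditions: NaH, HCO2Et, THF, 0 °C to rt; then MeOCH2Cl, 0 °C
Reagents that add atoms: ethyl formate, CCOC=O; chloromethyl methyl ether, COCCl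
Why: Claisen formylation should occur at the unhindered alkoxymethylene (C10 is neopentyl) and O-alkylation of the enolate should give the push–pull enol ether, expected as the Z isomer with the new ether trans to the acyl group.

Step 9
Reactants: 13 (Z)-3,4-bis(methoxymethoxy)-1-(1-methylcyclopenta-2,4-dien-1-yl)but-3-en-2-one
Product: 14 tricyclic ketone (norbornene with bridgeheads C3 and C13, alkene C2=C14 and methyl-bearing bridge C1, fused to the cyclopentanone C1–C10–C11(=O)–C12–C13; endo methoxymethyl ethers at C12 and C4)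
Conditions: Cu(SbF6)2 with 2,2'-(propane-2,2-diyl)bis[(4S)-4-tert-butyl-4,5-dihydrooxazole] (10 mol %), CH2Cl2, −20 °C to rt
Reagents that add atoms: none
Why: Intramolecular Diels–Alder reaction in which the two-atom tether forces C11 exo and joins C12 and C4 to the two diene termini, the Z dienophile puts both ethers endo, and the copper bis(oxazoline) complex, chelated by the C11 carbonyl and the C12 ether oxygen, should select one of the two enantiotopic termini (ligand antipode chosen accordingly), so that C1, C3, C12 and C13 are set at once.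

Step 10
Reactants: 14 tricyclic ketone
Product: 16 syn aldol adduct (14 with an exo, α-oriented CH(OH)CO2Me group at C10), via triisopropoxytitanium enolate 15 (not isolated)
Conditions: LiN(iPr)2, THF, −78 °C; ClTi(OiPr)3, −78 to −40 °C; methyl glyoxylate, −78 °C
Reagents that add atoms: methyl glyoxylate, COC(=O)C=O
Why: Titanium enolate aldol addition, in which only C10 can enolize (C12 is a bridgehead of the second bicycle), the aldehyde should approach the exo face of the norbornanone-like ring to set C10, and the triisopropoxytitanium enolate of a cyclic ketone should favour the syn adduct needed for C9.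

Step 11
Reactants: 16 syn aldol adduct
Product: 17 tertiary alcohol (C11 with α-methyl and β-hydroxyl)
Conditions: MeLi, CeCl3, THF, −78 °C
Reagents that add atoms: methyllithium, [Li]C
Why: The weakly basic organocerium reagent should add 1,2 to the C11 ketone from the exo face of the cage (leaving the ester, whose neighbour is an alkoxide, untouched), which puts the methyl α and the hydroxyl β.

Step 12
Reactants: 17 tertiary alcohol
Product: 18 9,11-bis(triethylsilyl) ether
Conditions: Et3SiOTf, 2,6-lutidine, CH2Cl2, −78 to 0 °C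
Reagents that add atoms: triethylsilyl trifluoromethanesulfonate, CC[Si](CC)(CC)OS(=O)(=O)C(F)(F)F
Why: Silyl triflate silylation caps the secondary C9 and the tertiary C11 hydroxyl, so that only the C4/C12 diol is cleaved later and the C12 ketone is shielded in the samarium step.

Step 13
Reactants: 18 9,11-bis(triethylsilyl) ether
Product: 19 β-keto ester (C8 ketone, C17 methyl, C19 methyl ester; C17 epimers)
Conditions: methyl propanoate, LiN(iPr)2 (3 equiv), THF, −78 °C; then 18, −78 to −20 °C
Reagents that add atoms: methyl propanoate, CCC(=O)OC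
Why: Crossed Claisen condensation of the preformed lithium enolate with the α-silyloxy methyl ester should be driven by deprotonation of the β-keto ester formed.

Step 14
Reactants: 19 β-keto ester
Product: 20 C4,C12 cis-diol
Conditions: ZnBr2, n-PrSH, CH2Cl2, 0 °C
Reagents that add atoms: none
Why: Lewis acid and thiol cleavage of the two methoxymethyl ethers should leave the silyl ethers and the β-keto ester in place.

Step 15
Reactants: 20 C4,C12 cis-diol
Product: 21 diquinane keto aldehyde (C4 aldehyde on C3, C12 ketone)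
Conditions: NaIO4, THF/pH 7 buffer, 0 °C
Reagents that add atoms: none
Why: Periodate glycol cleavage of the endo,endo cis-diol cuts the temporary C4–C12 bond, releases the strain of the norbornene and reveals the cis-diquinane with all ring stereocenters in place.

Step 16
Reactants: 21 diquinane keto aldehyde; 5 (S)-3-iodo-1,2-bis(triethylsilyloxy)but-3-ene
Product: 22 (4S)-allylic alcohol (C4–C5 bond, C5=C16 methylene)
Conditions: CrCl2, NiCl2 (cat.), chiral oxazoline–sulfonamide ligand, Et3N, THF, rt
Reagents that add atoms: none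
Why: Nozaki–Hiyama–Kishi coupling adds the vinyl chromium species only to the aldehyde (ketones and the β-keto ester are tolerated) and the chiral ligand on chromium, chosen in the antipode that favours 4S, should set C4.

Step 17
Reactants: 22 (4S)-allylic alcohol
Product: 23 C4 acetate
Conditions: Ac2O, pyridine, DMAP (cat.), CH2Cl2, 0 °C
Reagents that add atoms: acetic anhydride, CC(=O)OC(C)=O
Why: Acetylation of the only free secondary alcohol installs the first of the two target acetates.

Step 18
Reactants: 23 C4 acetate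
Product: 24 C7 aldehyde
Conditions: (COCl)2, DMSO, CH2Cl2, −78 to −40 °C; then i-Pr2NEt, −78 to 0 °C
Reagents that add atoms: none
Why: Swern oxidation should convert the primary triethylsilyl ether directly into the aldehyde while the secondary and tertiary silyl ethers stay, and the hindered base limits epimerization at C6.

Step 19
Reactants: 24 C7 aldehyde
Product: 26 nine-membered β-hydroxy γ-lactone 6,9,11-tris(triethylsilyl) ether, via samarium diolate 25 (not isolated)
Conditions: SmI2 (3 equiv), THF (2 mM), −78 to 0 °C; aq. NH4Cl; then DBU (cat.), CH2Cl2, rt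
Reagents that add atoms: none
Why: Divalent samarium reduces the C7 aldehyde to a ketyl, which adds to the C8 ketone held as a samarium chelate of the β-keto ester; a second electron gives the trivalent samarium diolate 25, whose C7 alkoxide attacks the C19 methyl ester. The closest known reaction type is the SmI2 keto–aldehyde pinacol cyclization with in situ lactonization of a γ-hydroxy ester. The nine-membered carbocycle closes by 9-exo-trig attack of the C7 ketyl carbon on the C8 carbonyl and the γ-lactone by 5-exo-trig acyl substitution. C7 and C8 are set together: one samarium bridging both oxygens makes the diol cis on the new ring, and each new C–O bond should lie anti to the flanking silyloxy group at C6 or C9, as in pinacol cyclizations of dicarbonyls flanked by alkoxy groups, which gives the trans,cis,trans array from C6 to C9; C17 is then settled under thermodynamic control by DBU (methyl trans to C9). The step needs reduction of the aldehyde in preference to the C12 ketone and to cleavage of the α-silyloxy groups; low temperature, the absence of HMPA, shielding of C12 by the C11 silyl ether and the chelating β-keto ester should secure this, and high dilution with both arms held on neighbours of C1 should favour ring closure over dimerization.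

Step 20
Reactants: 26 nine-membered β-hydroxy γ-lactone tris(triethylsilyl) ether
Product: 27 6,8,9,11-tetraol 4-acetate
Conditions: HF·pyridine, pyridine, THF, 0 °C to rt
Reagents that add atoms: none
Why: Fluoride desilylation removes the three silyl ethers without touching the acetate or the lactone.

Step 21
Reactants: 27 6,8,9,11-tetraol 4-acetate
Product: 28 6-chloro-8,9,11-triol 4-acetate
Conditions: PPh3, hexachloroacetone, CH2Cl2, −20 to 0 °C
Reagents that add atoms: hexachloroacetone, O=C(C(Cl)(Cl)Cl)C(Cl)(Cl)Cl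
Why: Appel-type chlorination should pick the allylic C6 hydroxyl over the hindered C9 and the tertiary hydroxyls and displace the oxyphosphonium by SN2 with inversion, which turns the chiral-pool C6 configuration into that of the target.

Step 22
Reactants: 28 6-chloro-8,9,11-triol 4-acetate
Product: 29 CNP0145188.1 (target)
Conditions: Ac2O, DMAP, pyridine, CH2Cl2, 0 °C to rt
Reagents that add atoms: acetic anhydride, CC(=O)OC(C)=O
Why: Acetylation of the only secondary hydroxyl (C9) leaves the two tertiary alcohols free.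

**Compound list**

1 | (S)-2,2-dimethyl-1,3-dioxolane-4-carbaldehyde | O=C[C@@H]1COC(C)(C)O1 | starting material
2 | (R)-4-ethynyl-2,2-dimethyl-1,3-dioxolane | C#C[C@@H]1COC(C)(C)O1 | intermediate
3 | (S)-4-(1-iodovinyl)-2,2-dimethyl-1,3-dioxolane (not isolated) | C=C(I)[C@@H]1COC(C)(C)O1 | intermediate
4 | (S)-3-iodobut-3-ene-1,2-diol | C=C(I)[C@@H](O)CO | intermediate
5 | (S)-3-iodo-1,2-bis(triethylsilyloxy)but-3-ene | C=C(I)[C@@H](O[Si](CC)(CC)CC)CO[Si](CC)(CC)CC | intermediate
6 | 2-methylcyclopentane-1,3-dione | CC1C(=O)CCC1=O | starting material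
7 | 2-bromo-N-methoxy-N-methylacetamide | CON(C)C(=O)CBr | starting material
8 | N-methoxy-N-methyl-2-(1-methyl-2,5-dioxocyclopentyl)acetamide | CON(C)C(=O)CC1(C)C(=O)CCC1=O | intermediate
9 | 5-[2-(methoxy(methyl)amino)-2-oxoethyl]-5-methylcyclopenta-1,3-diene-1,4-diyl bis(trifluoromethanesulfonate) | CON(C)C(=O)CC1(C)C(OS(=O)(=O)C(F)(F)F)=CC=C1OS(=O)(=O)C(F)(F)F | intermediate
10 | N-methoxy-N-methyl-2-(1-methylcyclopenta-2,4-dien-1-yl)acetamide | CON(C)C(=O)CC1(C)C=CC=C1 | intermediate
11 | 1-(methoxymethoxy)-3-(1-methylcyclopenta-2,4-dien-1-yl)propan-2-one | COCOCC(=O)CC1(C)C=CC=C1 | intermediate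
12 | sodium enolate of the C12-hydroxymethylene derivative of 11 (not isolated; delocalized) | [Na+].[O-]C=C(OCOC)C(=O)CC1(C)C=CC=C1 | intermediate
13 | (Z)-3,4-bis(methoxymethoxy)-1-(1-methylcyclopenta-2,4-dien-1-yl)but-3-en-2-one | COCO/C=C(OCOC)/C(=O)CC1(C)C=CC=C1 | intermediate
14 | tricyclic ketone: Diels–Alder adduct with C11 ketone, endo OMOM at C12 and C4 | C[C@]12CC(=O)[C@]3(OCOC)[C@@H](OCOC)[C@H]1C=C[C@H]23 | intermediate
15 | triisopropoxytitanium enolate of 14 (C10=C11; not isolated) | C[C@]12C=C(O[Ti](OC(C)C)(OC(C)C)OC(C)C)[C@]3(OCOC)[C@@H](OCOC)[C@H]1C=C[C@H]23 | intermediate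
16 | syn aldol adduct: exo CH(OH)CO2Me at C10 | C[C@]12[C@@H]([C@H](O)C(=O)OC)C(=O)[C@]3(OCOC)[C@@H](OCOC)[C@H]1C=C[C@H]23 | intermediate
17 | C11 tertiary alcohol (α-methyl, β-hydroxyl) | C[C@]12[C@@H]([C@H](O)C(=O)OC)[C@](C)(O)[C@]3(OCOC)[C@@H](OCOC)[C@H]1C=C[C@H]23 | intermediate
18 | 9,11-bis(triethylsilyl) ether of 17 | C[C@]12[C@@H]([C@H](O[Si](CC)(CC)CC)C(=O)OC)[C@](C)(O[Si](CC)(CC)CC)[C@]3(OCOC)[C@@H](OCOC)[C@H]1C=C[C@H]23 | intermediate
19 | β-keto ester (C8 ketone, C17 epimers) | C[C@]12[C@@H]([C@H](O[Si](CC)(CC)CC)C(=O)C(C)C(=O)OC)[C@](C)(O[Si](CC)(CC)CC)[C@]3(OCOC)[C@@H](OCOC)[C@H]1C=C[C@H]23 | intermediate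
20 | C4,C12 cis-diol | C[C@]12[C@@H]([C@H](O[Si](CC)(CC)CC)C(=O)C(C)C(=O)OC)[C@](C)(O[Si](CC)(CC)CC)[C@]3(O)[C@@H](O)[C@H]1C=C[C@H]23 | intermediate
21 | diquinane keto aldehyde | O=C[C@H]2C=C[C@H]3C(=O)[C@@](C)(O[Si](CC)(CC)CC)[C@H]([C@H](O[Si](CC)(CC)CC)C(=O)C(C)C(=O)OC)[C@@]23C | intermediate
22 | (4S)-allylic alcohol | C=C([C@@H](O[Si](CC)(CC)CC)CO[Si](CC)(CC)CC)[C@@H](O)[C@H]2C=C[C@H]3C(=O)[C@@](C)(O[Si](CC)(CC)CC)[C@H]([C@H](O[Si](CC)(CC)CC)C(=O)C(C)C(=O)OC)[C@@]23C | intermediate
23 | C4 acetate | C=C([C@@H](O[Si](CC)(CC)CC)CO[Si](CC)(CC)CC)[C@@H](OC(C)=O)[C@H]2C=C[C@H]3C(=O)[C@@](C)(O[Si](CC)(CC)CC)[C@H]([C@H](O[Si](CC)(CC)CC)C(=O)C(C)C(=O)OC)[C@@]23C | intermediate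
24 | C7 aldehyde | C=C([C@@H](O[Si](CC)(CC)CC)C=O)[C@@H](OC(C)=O)[C@H]2C=C[C@H]3C(=O)[C@@](C)(O[Si](CC)(CC)CC)[C@H]([C@H](O[Si](CC)(CC)CC)C(=O)C(C)C(=O)OC)[C@@]23C | intermediate
25 | trivalent samarium 7,8-diolate of the ring-closed methyl ester (not isolated) | C=C1[C@@H](OC(C)=O)[C@H]2C=C[C@H]3C(=O)[C@@](C)(O[Si](CC)(CC)CC)[C@H]([C@H](O[Si](CC)(CC)CC)[C@]([O-])(C(C)C(=O)OC)[C@@H]([O-])[C@@H]1O[Si](CC)(CC)CC)[C@@]23C.[Sm+3].[Sm+3].[I-].[I-].[I-].[I-] | intermediate
26 | nine-membered β-hydroxy γ-lactone, 6,9,11-tris(triethylsilyl) ether | C=C1[C@@H](OC(C)=O)[C@H]2C=C[C@H]3C(=O)[C@@](C)(O[Si](CC)(CC)CC)[C@H]([C@H](O[Si](CC)(CC)CC)[C@]4(O)[C@@H](C)C(=O)O[C@H]4[C@@H]1O[Si](CC)(CC)CC)[C@@]23C | intermediate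
27 | 6,8,9,11-tetraol 4-acetate | C=C1[C@@H](OC(C)=O)[C@H]2C=C[C@H]3C(=O)[C@@](C)(O)[C@H]([C@H](O)[C@]4(O)[C@@H](C)C(=O)O[C@H]4[C@@H]1O)[C@@]23C | intermediate
28 | 6-chloro-8,9,11-triol 4-acetate | C=C1[C@@H](OC(C)=O)[C@H]2C=C[C@H]3C(=O)[C@@](C)(O)[C@H]([C@H](O)[C@]4(O)[C@@H](C)C(=O)O[C@H]4[C@H]1Cl)[C@@]23C | intermediate
29 | CNP0145188.1 | C=C1[C@@H](OC(C)=O)[C@H]2C=C[C@H]3C(=O)[C@@](C)(O)[C@H]([C@H](OC(C)=O)[C@]4(O)[C@@H](C)C(=O)O[C@H]4[C@H]1Cl)[C@@]23C | target

**Counts and risks**

Total step count: 22. Longest linear sequence: 19 steps (steps 4 to 22, from 2-methylcyclopentane-1,3-dione).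

Steps most likely to fail:

1. Step 19 (key step). The ketyl may lose the neighbouring silyloxy group, the C12 ketone may be reduced, or the medium ring may close too slowly, so that simple reduction or dimerization wins. The fallback makes the C7–C8 bond without a reductant and sets out from acetate 23. Enol triflation of the β-keto ester (NaH, Tf2O, CH2Cl2, −78 °C) would give the (Z)-enol triflate F1. Swern oxidation as in step 18 would give the aldehyde F2. An intramolecular Nozaki–Hiyama–Kishi reaction (CrCl2, NiCl2 cat., DMSO, high dilution) would close the nine-membered ring, and the chromium alkoxide would lactonize to the butenolide F3. Nucleophilic epoxidation (t-BuOOH, DBU) would give the 8,17-epoxy lactone F4. Reductive opening at C17 with Cp2TiCl (from Cp2TiCl2 and Zn, THF), followed by DBU equilibration of C17, would return to the route at 26. The weak point of this fallback is the face of the epoxidation.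

2. Step 9. Enantioselection by the copper complex may be poor, or the Lewis acid may strip the acetal ethers. The fallback replaces asymmetric catalysis by resolution and sets out from 13. Thermal cycloaddition (toluene, 80 °C) would give 14 together with its enantiomer F5. The aldol of step 10 would then give 16 together with its enantiomer F6. Preparative HPLC on a chiral stationary phase would separate them, and the route is rejoined at 16.

3. Step 21. The displacement may go with allylic transposition to the primary C16 chloride, or the C9 hydroxyl and the 8,9-diol may react. The fallback frees only the allylic alcohol and sets out from 26. Mild acid (PPTS, MeOH, CH2Cl2, 0 °C) should remove the least hindered, allylic C6 silyl ether to give the C6 alcohol F7. The same PPh3/hexachloroacetone chlorination would give the C6 chloride F8. HF·pyridine would then return to the route at 28.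

**Further compounds**

F1 | step 19 | (Z)-enol triflate of the β-keto ester of 23 | C=C([C@@H](O[Si](CC)(CC)CC)CO[Si](CC)(CC)CC)[C@@H](OC(C)=O)[C@H]2C=C[C@H]3C(=O)[C@@](C)(O[Si](CC)(CC)CC)[C@H]([C@H](O[Si](CC)(CC)CC)/C(OS(=O)(=O)C(F)(F)F)=C(\C)C(=O)OC)[C@@]23C
F2 | step 19 | C7 aldehyde enol triflate | C=C([C@@H](O[Si](CC)(CC)CC)C=O)[C@@H](OC(C)=O)[C@H]2C=C[C@H]3C(=O)[C@@](C)(O[Si](CC)(CC)CC)[C@H]([C@H](O[Si](CC)(CC)CC)/C(OS(=O)(=O)C(F)(F)F)=C(\C)C(=O)OC)[C@@]23C
F3 | step 19 | nine-membered butenolide (C8=C17) | C=C1[C@@H](OC(C)=O)[C@H]2C=C[C@H]3C(=O)[C@@](C)(O[Si](CC)(CC)CC)[C@H]([C@H](O[Si](CC)(CC)CC)C4=C(C)C(=O)O[C@H]4[C@@H]1O[Si](CC)(CC)CC)[C@@]23C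
F4 | step 19 | 8,17-epoxy lactone | C=C1[C@@H](OC(C)=O)[C@H]2C=C[C@H]3C(=O)[C@@](C)(O[Si](CC)(CC)CC)[C@H]([C@H](O[Si](CC)(CC)CC)[C@@]45O[C@@]5(C)C(=O)O[C@H]4[C@@H]1O[Si](CC)(CC)CC)[C@@]23C
F5 | step 9 | enantiomer of 14 | C[C@@]12CC(=O)[C@@]3(OCOC)[C@H](OCOC)[C@@H]1C=C[C@@H]23
F6 | step 9 | enantiomer of 16 | C[C@@]12[C@H]([C@@H](O)C(=O)OC)C(=O)[C@@]3(OCOC)[C@H](OCOC)[C@@H]1C=C[C@@H]23
F7 | step 21 | C6 alcohol 9,11-bis(triethylsilyl) ether | C=C1[C@@H](OC(C)=O)[C@H]2C=C[C@H]3C(=O)[C@@](C)(O[Si](CC)(CC)CC)[C@H]([C@H](O[Si](CC)(CC)CC)[C@]4(O)[C@@H](C)C(=O)O[C@H]4[C@@H]1O)[C@@]23C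
F8 | step 21 | C6 chloride 9,11-bis(triethylsilyl) ether | C=C1[C@@H](OC(C)=O)[C@H]2C=C[C@H]3C(=O)[C@@](C)(O[Si](CC)(CC)CC)[C@H]([C@H](O[Si](CC)(CC)CC)[C@]4(O)[C@@H](C)C(=O)O[C@H]4[C@H]1Cl)[C@@]23C
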